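**Retrosynthetic overview**
- The CH2 bridge is cut last: Mannich-type union at C3 of the two 4-hydroxy-2-pyrones, one on the (3R,4R)-tetralone half and one on the achiral naphthalene half. The naphthalene half is made from the tetralone half by dehydrative aromatisation, so only one monomer is built.
- The tetralone carbocycle comes from a catalyst-controlled intramolecular aldol (acetyl CH3 onto benzoyl C=O) of an aryl diketone, which sets C3 and C4 together.
- Key step: the aryl–CH bond of that diketone is made by one-pot desymmetrising mono C–O activation/α-arylation of C2v-symmetric 2',6'-dihydroxyacetophenone with a phenacyl pyrone. The untouched OH becomes the C8 phenol.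
- The phenacyl pyrone comes from triacetic acid lactone by O-benzylation and lateral benzoylation with methyl benzoate.
- Ring order: pyrone and benzenoid rings are bought; the tetralone ring closes in step 4; the second naphthalene ring arises from it in step 6; the bridge is made in step 7.

ProPhenol, 2,6-bis{[2-(hydroxydiphenylmethyl)pyrrolidin-1-yl]methyl}-4-methylphenol, is defined as the enantiomer that gives the (3R,4R) ketol in step 4; a pilot run settles the choice.

Step 1
Reactants: 1 4-hydroxy-6-methyl-2H-pyran-2-one (triacetic acid lactone); 2 benzyl alcohol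
Product: 3 4-(benzyloxy)-6-methyl-2H-pyran-2-one
Conditions: PPh3, DIAD, THF, 0 °C → rt
Reagents that add atoms: benzyl alcohol 2, OCc1ccccc1
Why: Mitsunobu etherification uses the acidic pyrone 4-OH (pKa about 5) as pronucleophile and alkylates it on oxygen, avoiding the C3-benzylation that benzyl halide plus base would give.

Step 2
Reactants: 3 4-(benzyloxy)-6-methyl-2H-pyran-2-one; 4 methyl benzoate
Product: 5 4-(benzyloxy)-6-(2-oxo-2-phenylethyl)-2H-pyran-2-one
Conditions: LiN(iPr)2 (2.1 equiv), THF, −78 °C; then 4, −78 → −20 °C; aq. HCl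
Reagents that add atoms: methyl benzoate 4, COC(=O)c1ccccc1
Why: Lateral (vinylogous) lithiation of the 6-methyl group gives a trienolate that undergoes Claisen-type acylation by the ester, and the second equivalent of base holds the more acidic ketone product as its enolate so that no second addition occurs.

Step 3
Reactants: 5 4-(benzyloxy)-6-(2-oxo-2-phenylethyl)-2H-pyran-2-one; 6 2',6'-dihydroxyacetophenone [1-(2,6-dihydroxyphenyl)ethan-1-one]; 7 nonafluorobutane-1-sulfonyl fluoride
Product: 9 aldol precursor 6-[1-(2-acetyl-3-hydroxyphenyl)-2-oxo-2-phenylethyl]-4-(benzyloxy)-2H-pyran-2-one (racemic), via aryl nonaflate 8 (not isolated)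
Conditions: one pot: 6, 7 (1.05 equiv), Cs2CO3, THF, 0 °C → rt; then 5, Pd2(dba)3 (2.5 mol %), tBuXPhos (6 mol %), Cs2CO3, 60 °C; aq. NH4Cl
Reagents that add atoms: 2',6'-dihydroxyacetophenone 6, CC(=O)c1c(O)cccc1O
Why: Desymmetrisation of the two equivalent phenolic OH groups by mono-nonaflation (the remaining OH is deactivated in its chelate to the acetyl group) is followed by palladium-catalysed enolate α-arylation (Buchwald–Hartwig type, zerovalent palladium inserting into the C–ONf bond) of the doubly stabilised carbanion of 5; the cesium enolate/phenoxide of 9 cannot close by aldol, so 9 is isolated after the quench, with its new methine centre racemic and configurationally labile until step 4.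

Step 4
Reactants: 9 6-[1-(2-acetyl-3-hydroxyphenyl)-2-oxo-2-phenylethyl]-4-(benzyloxy)-2H-pyran-2-one
Product: 10 (3R,4R)-4-[4-(benzyloxy)-2-oxo-2H-pyran-6-yl]-3,8-dihydroxy-3-phenyl-3,4-dihydronaphthalen-1(2H)-one
Conditions: ProPhenol (10 mol %, using the enantiomer that gives 10), Et2Zn (20 mol %), 4 Å MS, THF, 0 °C; aq. NH4Cl
Reagents that add atoms: none
Why: Proposed new method: the phenol and acetyl carbonyl of 9 chelate one zinc of the dinuclear Et2Zn–ProPhenol catalyst as a zinc phenoxide, which acidifies the acetyl CH3 selectively so that the zinc enolate forms there and adds intramolecularly to the benzoyl ketone held on the second zinc (closest known reaction: the dinuclear-zinc ProPhenol direct aldol of aryl methyl ketones, here as a 6-membered ring closure), the chiral pocket fixing the carbonyl face and hence C3 as R, while the acidic C4–H (α to benzoyl, vinylogous to the pyrone) epimerises quickly so both antipodes of 9 funnel through the transition state with the pyrone pseudo-axial and anti to the forming C3–O bond, giving the 3,4-trans (3R,4R) ketol by dynamic kinetic resolution.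

Step 5
Reactants: 10 (3R,4R)-4-[4-(benzyloxy)-2-oxo-2H-pyran-6-yl]-3,8-dihydroxy-3-phenyl-3,4-dihydronaphthalen-1(2H)-one
Product: 11 (3R,4R)-3,8-dihydroxy-4-(4-hydroxy-2-oxo-2H-pyran-6-yl)-3-phenyl-3,4-dihydronaphthalen-1(2H)-one
Conditions: H2 (1 atm), 10% Pd/C, EtOAc, rt, 1 h
Reagents that add atoms: none
Why: Hydrogenolysis of the benzyl vinylogous ester is much faster than reduction of the aryl ketone, the pyrone ring or the tertiary benzylic alcohol, and the neutral conditions leave the β-hydroxy ketone and both stereocentres untouched.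

Step 6
Reactants: 11 (3R,4R)-3,8-dihydroxy-4-(4-hydroxy-2-oxo-2H-pyran-6-yl)-3-phenyl-3,4-dihydronaphthalen-1(2H)-one (about half of the batch)
Product: 12 6-(4,5-dihydroxy-2-phenylnaphthalen-1-yl)-4-hydroxy-2H-pyran-2-one
Conditions: p-TsOH·H2O (10 mol %), THF, 50 °C
Reagents that add atoms: none
Why: Acid-catalysed E1 dehydration of the tertiary benzylic β-hydroxy ketone followed by enolisation gives the aromatic naphthalene-1,8-diol; both stereocentres are deliberately destroyed (12 is achiral), so stereochemically impure 11 can be used here.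

Step 7
Reactants: 12 6-(4,5-dihydroxy-2-phenylnaphthalen-1-yl)-4-hydroxy-2H-pyran-2-one; 13 N,N,N',N'-tetramethylmethanediamine [bis(dimethylamino)methane]; 11 (3R,4R)-3,8-dihydroxy-4-(4-hydroxy-2-oxo-2H-pyran-6-yl)-3-phenyl-3,4-dihydronaphthalen-1(2H)-one
Product: 16 wailupemycin I, via Mannich base 14 (not isolated), via pyrandione methide 15 (not isolated)
Conditions: 12, 13 (1.0 equiv), MeCN, 0 °C → rt, evaporate volatiles; then 11 (1.0 equiv), MeCN, 40 °C
Reagents that add atoms: N,N,N',N'-tetramethylmethanediamine 13, CN(C)CN(C)C; tetralone pyrone 11, O=C1C[C@](O)(c2ccccc2)[C@H](c2cc(O)cc(=O)o2)c2cccc(O)c21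
Why: Mannich aminomethylation occurs at C3 of the 4-hydroxy-2-pyrone of 12 (acidic enough to activate the aminal and the most C-nucleophilic site), then thermal loss of dimethylamine gives the 3-methylidene-pyran-2,4-dione, which is trapped by Michael addition of C3 of pyrone 11; no stereocentre is formed and the mild amine-buffered conditions leave C3 and C4 of 11 untouched.

**Compound list**
1 | 4-hydroxy-6-methyl-2H-pyran-2-one (triacetic acid lactone) | Cc1cc(O)cc(=O)o1 | starting material
2 | benzyl alcohol | OCc1ccccc1 | starting material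
3 | 4-(benzyloxy)-6-methyl-2H-pyran-2-one | Cc1cc(OCc2ccccc2)cc(=O)o1 | intermediate
4 | methyl benzoate | COC(=O)c1ccccc1 | starting material
5 | 4-(benzyloxy)-6-(2-oxo-2-phenylethyl)-2H-pyran-2-one | O=C(Cc1cc(OCc2ccccc2)cc(=O)o1)c1ccccc1 | intermediate
6 | 2',6'-dihydroxyacetophenone | CC(=O)c1c(O)cccc1O | starting material
7 | nonafluorobutane-1-sulfonyl fluoride | O=S(=O)(F)C(F)(F)C(F)(F)C(F)(F)C(F)(F)F | starting material
8 | 2-acetyl-3-hydroxyphenyl nonafluorobutane-1-sulfonate | CC(=O)c1c(O)cccc1OS(=O)(=O)C(F)(F)C(F)(F)C(F)(F)C(F)(F)F | intermediate (not isolated)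
9 | 6-[1-(2-acetyl-3-hydroxyphenyl)-2-oxo-2-phenylethyl]-4-(benzyloxy)-2H-pyran-2-one (racemic, labile methine) | CC(=O)c1c(O)cccc1C(C(=O)c1ccccc1)c1cc(OCc2ccccc2)cc(=O)o1 | intermediate
10 | (3R,4R)-4-[4-(benzyloxy)-2-oxo-2H-pyran-6-yl]-3,8-dihydroxy-3-phenyl-3,4-dihydronaphthalen-1(2H)-one | O=C1C[C@](O)(c2ccccc2)[C@H](c2cc(OCc3ccccc3)cc(=O)o2)c2cccc(O)c21 | intermediate
11 | (3R,4R)-3,8-dihydroxy-4-(4-hydroxy-2-oxo-2H-pyran-6-yl)-3-phenyl-3,4-dihydronaphthalen-1(2H)-one | O=C1C[C@](O)(c2ccccc2)[C@H](c2cc(O)cc(=O)o2)c2cccc(O)c21 | intermediate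
12 | 6-(4,5-dihydroxy-2-phenylnaphthalen-1-yl)-4-hydroxy-2H-pyran-2-one | O=c1cc(O)cc(-c2c(-c3ccccc3)cc(O)c3c(O)cccc23)o1 | intermediate
13 | N,N,N',N'-tetramethylmethanediamine | CN(C)CN(C)C | starting material
14 | 3-[(dimethylamino)methyl]-6-(4,5-dihydroxy-2-phenylnaphthalen-1-yl)-4-hydroxy-2H-pyran-2-one | CN(C)Cc1c(O)cc(-c2c(-c3ccccc3)cc(O)c3c(O)cccc23)oc1=O | intermediate (not isolated)
15 | 6-(4,5-dihydroxy-2-phenylnaphthalen-1-yl)-3-methylidene-2H-pyran-2,4(3H)-dione | C=C1C(=O)C=C(-c2c(-c3ccccc3)cc(O)c3c(O)cccc23)OC1=O | intermediate (not isolated)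
16 | wailupemycin I, 6-[(1R,2R)-2,5-dihydroxy-4-oxo-2-phenyl-1,2,3,4-tetrahydronaphthalen-1-yl]-3-{[6-(4,5-dihydroxy-2-phenylnaphthalen-1-yl)-4-hydroxy-2-oxo-2H-pyran-3-yl]methyl}-4-hydroxy-2H-pyran-2-one | O=C1C[C@](O)(c2ccccc2)[C@H](c2cc(O)c(Cc3c(O)cc(-c4c(-c5ccccc5)cc(O)c5c(O)cccc45)oc3=O)c(=O)o2)c2cccc(O)c21 | target

**Totals**
Total step count: 7.
Longest linear sequence: 7 steps (1 → 3 → 5 → 9 → 10 → 11 → 12 → 16).

**Steps most likely to fail**

Step 4 is the riskiest. It is a new catalytic asymmetric ketone–ketone aldol: the ee, the trans/cis ratio and the sense of induction are unproven, and the ketol can dehydrate to the naphthalene.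

Step 3 is next. The one-pot mono-nonaflation/α-arylation may suffer from bis-sulfonylation, diaryl ether formation from the free phenoxide, or sluggish reductive elimination of the hindered, stabilised enolate. The fallback sets out from 5 and builds the same aryl–CH bond by aryne chemistry. C-acetylation (AcCl, MgCl2, Et3N, MeCN) gives the C-acetylated diketone F1, 2-[4-(benzyloxy)-2-oxo-2H-pyran-6-yl]-1-phenylbutane-1,3-dione. CsF in MeCN with C2v-symmetric 2-(trimethylsilyl)-1,3-phenylene bis(trifluoromethanesulfonate) generates 3-(triflyloxy)benzyne F2. The carbanion of F1 attacks the aryne carbon remote from the triflate, and the aryl anion takes the acetyl group (aryne acyl-alkylation), giving the aryl triflate F3. Et4NOH in dioxane at rt cleaves the S–O bond, and the fallback comes back to the route at 9.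

Step 7 is third. The hazards are aminomethylation of the electron-rich naphthalenediol, homodimer formation by aminomethyl exchange, and base- or heat-induced retro-aldol or dehydration of 11. The fallback sets out from 11 and does not use 12 or 13. Two equivalents of 11 with one of aqueous formaldehyde (EtOH, rt) give the C2-symmetric bis-tetralone F4 as the only possible dimer. p-TsOH·H2O (cat.) in THF at 40 °C, stopped near half conversion, then dehydrates one of the two equivalent ketol units. Unreacted F4 is recycled, and the fallback comes back to the route at 16.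

**Further compounds**
F1 | step 3 | 2-[4-(benzyloxy)-2-oxo-2H-pyran-6-yl]-1-phenylbutane-1,3-dione | CC(=O)C(C(=O)c1ccccc1)c1cc(OCc2ccccc2)cc(=O)o1
F2 | step 3 | 3-(trifluoromethanesulfonyloxy)benzyne (2,3-didehydrophenyl trifluoromethanesulfonate) | O=S(=O)(OC1=CC=CC#C1)C(F)(F)F
F3 | step 3 | 2-acetyl-3-{1-[4-(benzyloxy)-2-oxo-2H-pyran-6-yl]-2-oxo-2-phenylethyl}phenyl trifluoromethanesulfonate | CC(=O)c1c(OS(=O)(=O)C(F)(F)F)cccc1C(C(=O)c1ccccc1)c1cc(OCc2ccccc2)cc(=O)o1
F4 | step 7 | 3,3'-methylenebis{6-[(1R,2R)-2,5-dihydroxy-4-oxo-2-phenyl-1,2,3,4-tetrahydronaphthalen-1-yl]-4-hydroxy-2H-pyran-2-one} | O=C1C[C@](O)(c2ccccc2)[C@H](c2cc(O)c(Cc3c(O)cc([C@@H]4c5cccc(O)c5C(=O)C[C@]4(O)c4ccccc4)oc3=O)c(=O)o2)c2cccc(O)c21
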